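**Retrosynthetic overview**
1. Target ⇐ hydrogenolysis of its tris‑benzyl‑protected form; C11 ⇐ substrate‑controlled hydrogenation of a C11=C12 allylic acetate, itself made by a singlet‑oxygen ene transposition.
2. Key bond C13–C14 ⇐ photochemical nickel‑catalysed deoxygenative alkyl–alkyl coupling of a homoallylic alcohol with (S)‑3‑bromo‑2‑methylpropan‑1‑ol, which brings C15.
3. C13 ⇐ formaldehyde ene reaction on the isopropenyl group (C11, C12, C18) carried over from carvone.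
4. Rings: the cyclohexane ring is bought as (R)‑carvone (C4) and C1 is set by conjugate reduction; the aromatic ring is then built onto it by a new [3+3] benzannulation.

Assumption: compounds 1, 3 and 10 and all unnumbered reagents are commercial; atom labels C1–C18 are the serrulatane labels of the target (C1 bears the ring methyl, C4 the side chain, C11 and C15 are the side‑chain stereocentres).

**Step 1**
Reactants: 1 (R)‑carvone
Product: 2 (2R,5R)‑2‑methyl‑5‑(prop‑1‑en‑2‑yl)cyclohexan‑1‑one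
Conditions: LiBH(s‑Bu)3, THF, −78 °C; then H2O, −78 °C → rt
Reagents that add atoms: none
Why: Conjugate (1,4) hydride reduction of the enone and protonation of the enolate should give mainly the trans, diequatorial ketone (expected about 9:1; the cis isomer is removed by chromatography), so C1 is set under control of the carvone stereocentre.

**Step 2**
Reactants: 3 ethyl 4‑(benzyloxy)‑3‑oxobutanoate
Product: 4 benzyl 4‑(benzyloxy)‑3‑oxobutanoate
Conditions: BnOH (1.2 equiv), DMAP (cat.), PhMe, reflux, EtOH distilled off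
Reagents that add atoms: benzyl alcohol, OCc1ccccc1
Why: Transesterification of a β‑keto ester, driven by removal of ethanol; no stereocentre is involved.

**Step 3**
Reactants: 4 benzyl 4‑(benzyloxy)‑3‑oxobutanoate
Product: 5 benzyl 4‑(benzyloxy)‑2‑(ethoxymethylidene)‑3‑oxobutanoate
Conditions: HC(OEt)3, Ac2O, 130 °C
Reagents that add atoms: triethyl orthoformate, CCOC(OCC)OCC
Why: Ethoxymethylenation (Claisen‑type condensation) of the doubly activated methylene with the orthoester, with acetic anhydride trapping the ethanol; E/Z mixture, no stereocentre.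

**Step 4**
Reactants: 2 (2R,5R)‑2‑methyl‑5‑(prop‑1‑en‑2‑yl)cyclohexan‑1‑one; 5 benzyl 4‑(benzyloxy)‑2‑(ethoxymethylidene)‑3‑oxobutanoate
Product: 8 benzyl (5R,8S)‑3,4‑bis(benzyloxy)‑5‑methyl‑8‑(prop‑1‑en‑2‑yl)‑5,6,7,8‑tetrahydronaphthalene‑2‑carboxylate, via dienone adduct 6 (not isolated), via phenol 7 (not isolated)
Conditions: LiN(i‑Pr)2, THF, −78 °C; 5, −78 → −20 °C; AcOH; then K2CO3, DMF, 70 °C; then BnBr, 50 °C
Reagents that add atoms: benzyl bromide, BrCc1ccccc1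
Why: Proposed new method: the kinetic lithium enolate of 2 (formed at the CH2, not at the methyl‑bearing carbon) attacks the ethoxy‑bearing carbon of the push–pull alkene 5 and expels ethoxide (addition–elimination, as enolates do with ethoxymethylenemalonates) to give the vinylogous tricarbonyl 6, whose most acidic hydrogen sits on the ring carbon between ketone and alkene, so under K2CO3 the ketone is enolised only on that side and the methyl‑bearing α‑carbon is not epimerised, the benzyloxy‑activated side‑chain CH2 then adds to the ring ketone in a six‑membered intramolecular aldol reaction and loss of water with tautomerisation aromatises irreversibly (OBn next to the methyl‑bearing ring carbon, H next to the isopropenyl‑bearing one), and the phenoxide is benzylated in the same flask; the closest known reactions are the Prelog‑type phenol synthesis from 2‑hydroxymethylene ketones with acetoacetic esters and the Chan–Brownbridge [3+3] cycloaromatisation, and no new stereocentre is formed.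

**Step 5**
Reactants: 8 benzyl (5R,8S)‑3,4‑bis(benzyloxy)‑5‑methyl‑8‑(prop‑1‑en‑2‑yl)‑5,6,7,8‑tetrahydronaphthalene‑2‑carboxylate
Product: 9 benzyl (5R,8S)‑3,4‑bis(benzyloxy)‑8‑(4‑hydroxybut‑1‑en‑2‑yl)‑5‑methyl‑5,6,7,8‑tetrahydronaphthalene‑2‑carboxylate
Conditions: (CH2O)n, Me2AlCl, CH2Cl2, 0 °C → rt; 1 M HCl
Reagents that add atoms: formaldehyde (as paraformaldehyde), C=O
Why: Me2AlCl‑promoted carbonyl‑ene reaction of formaldehyde on the only 1,1‑disubstituted alkene, with hydrogen taken from the methyl group (the ring C–H lies in the alkene plane) and methane loss from the aluminium alkoxide preventing Prins follow‑up; no stereocentre is formed.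

**Step 6**
Reactants: 9 benzyl (5R,8S)‑3,4‑bis(benzyloxy)‑8‑(4‑hydroxybut‑1‑en‑2‑yl)‑5‑methyl‑5,6,7,8‑tetrahydronaphthalene‑2‑carboxylate; 10 (S)‑3‑bromo‑2‑methylpropan‑1‑ol
Product: 12 benzyl (5R,8S)‑3,4‑bis(benzyloxy)‑8‑[(6R)‑7‑hydroxy‑6‑methylhept‑1‑en‑2‑yl]‑5‑methyl‑5,6,7,8‑tetrahydronaphthalene‑2‑carboxylate, via benzoxazoline ether 11 (not isolated)
Conditions: 9, 5,7‑di‑tert‑butyl‑3‑phenyl‑1,3‑benzoxazol‑3‑ium tetrafluoroborate (1.0 equiv), pyridine, t‑BuOMe, rt; then 10 (3 equiv), [Ir(ppy)2(dtbbpy)]PF6 (1 mol %), NiBr2·dme/dtbbpy (5 mol %), quinuclidine, DMA, 450 nm LEDs, rt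
Reagents that add atoms: none
Why: Metallaphotoredox deoxygenative C(sp3)–C(sp3) cross‑coupling, in which photocatalytic oxidation and β‑scission of the pre‑formed adduct 11 release the primary C13 radical and nickel joins it to the primary bromide 10; the free hydroxyl of 10 is not activated because the benzoxazolium salt is consumed beforehand, and the C15 stereocentre is not at a reacting carbon.

**Step 7**
Reactants: 12 benzyl (5R,8S)‑3,4‑bis(benzyloxy)‑8‑[(6R)‑7‑hydroxy‑6‑methylhept‑1‑en‑2‑yl]‑5‑methyl‑5,6,7,8‑tetrahydronaphthalene‑2‑carboxylate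
Product: 15 benzyl (5R,8R)‑8‑[(6R)‑1,7‑diacetoxy‑6‑methylhept‑2‑en‑2‑yl]‑3,4‑bis(benzyloxy)‑5‑methyl‑5,6,7,8‑tetrahydronaphthalene‑2‑carboxylate, via allylic hydroperoxide 13 (not isolated), via allylic diol 14 (not isolated)
Conditions: O2, tetraphenylporphyrin (cat.), CH2Cl2, 0 °C, white LEDs; then PPh3; then Ac2O, pyridine, DMAP (cat.), rt
Reagents that add atoms: dioxygen, O=O; acetic anhydride, CC(=O)OC(C)=O
Why: Schenck ene reaction of photosensitised singlet oxygen puts oxygen on the terminal CH2 (C18) and takes a hydrogen from the chain CH2 (C12; the ring C–H is held in the alkene plane), moving the double bond to C11=C12, after which PPh3 reduces the hydroperoxide and both primary alcohols are acetylated (E/Z mixture, no stereocentre yet).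

**Step 8**
Reactants: 15 benzyl (5R,8R)‑8‑[(6R)‑1,7‑diacetoxy‑6‑methylhept‑2‑en‑2‑yl]‑3,4‑bis(benzyloxy)‑5‑methyl‑5,6,7,8‑tetrahydronaphthalene‑2‑carboxylate
Product: 16 benzyl (5R,8S)‑8‑[(2S,6R)‑1,7‑diacetoxy‑6‑methylheptan‑2‑yl]‑3,4‑bis(benzyloxy)‑5‑methyl‑5,6,7,8‑tetrahydronaphthalene‑2‑carboxylate
Conditions: H2 (1 atm), [Ir(cod)(PCy3)(py)]PF6 (5 mol %), CH2Cl2, rt
Reagents that add atoms: none
Why: Homogeneous alkene hydrogenation with the cationic iridium catalyst, which leaves benzyl groups and the allylic acetate intact; with the ring C–H eclipsing the C11=C12 bond (allylic 1,3‑strain), hydrogen is predicted to add to the face away from the aryl ring, the sense seen in additions to isopropenyl groups next to a ring stereocentre, giving the (S) centre at C11 from either alkene isomer.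

**Step 9**
Reactants: 16 benzyl (5R,8S)‑8‑[(2S,6R)‑1,7‑diacetoxy‑6‑methylheptan‑2‑yl]‑3,4‑bis(benzyloxy)‑5‑methyl‑5,6,7,8‑tetrahydronaphthalene‑2‑carboxylate
Product: 17 (5R,8S)‑8‑[(2S,6R)‑1,7‑diacetoxy‑6‑methylheptan‑2‑yl]‑3,4‑dihydroxy‑5‑methyl‑5,6,7,8‑tetrahydronaphthalene‑2‑carboxylic acid
Conditions: H2 (1 atm), Pd/C (10 wt % palladium on carbon), EtOAc, rt
Reagents that add atoms: none
Why: Hydrogenolysis of the two benzyl ethers and the benzyl ester frees the catechol and the carboxylic acid, while the alkyl acetates and all four stereocentres are untouched.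

**Compound list**
1 | (R)‑carvone, (5R)‑2‑methyl‑5‑(prop‑1‑en‑2‑yl)cyclohex‑2‑en‑1‑one | CC(=C)[C@@H]1CC=C(C)C(=O)C1 | starting material
2 | (2R,5R)‑2‑methyl‑5‑(prop‑1‑en‑2‑yl)cyclohexan‑1‑one (trans‑dihydrocarvone) | CC(=C)[C@@H]1CC[C@@H](C)C(=O)C1 | intermediate
3 | ethyl 4‑(benzyloxy)‑3‑oxobutanoate | CCOC(=O)CC(=O)COCc1ccccc1 | starting material
4 | benzyl 4‑(benzyloxy)‑3‑oxobutanoate | O=C(CC(=O)COCc1ccccc1)OCc1ccccc1 | intermediate
5 | benzyl 4‑(benzyloxy)‑2‑(ethoxymethylidene)‑3‑oxobutanoate (E/Z mixture) | CCOC=C(C(=O)COCc1ccccc1)C(=O)OCc1ccccc1 | intermediate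
6 | benzyl 4‑(benzyloxy)‑2‑{[(3R,6R)‑3‑methyl‑2‑oxo‑6‑(prop‑1‑en‑2‑yl)cyclohexyl]methylidene}‑3‑oxobutanoate (mixture at ring C1 and at the alkene) | CC(=C)[C@@H]1CC[C@@H](C)C(=O)C1C=C(C(=O)COCc1ccccc1)C(=O)OCc1ccccc1 | intermediate (not isolated)
7 | benzyl (5R,8S)‑4‑(benzyloxy)‑3‑hydroxy‑5‑methyl‑8‑(prop‑1‑en‑2‑yl)‑5,6,7,8‑tetrahydronaphthalene‑2‑carboxylate | CC(=C)[C@@H]1CC[C@@H](C)c2c1cc(C(=O)OCc3ccccc3)c(O)c2OCc4ccccc4 | intermediate (not isolated)
8 | benzyl (5R,8S)‑3,4‑bis(benzyloxy)‑5‑methyl‑8‑(prop‑1‑en‑2‑yl)‑5,6,7,8‑tetrahydronaphthalene‑2‑carboxylate | CC(=C)[C@@H]1CC[C@@H](C)c2c1cc(C(=O)OCc3ccccc3)c(OCc4ccccc4)c2OCc5ccccc5 | intermediate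
9 | benzyl (5R,8S)‑3,4‑bis(benzyloxy)‑8‑(4‑hydroxybut‑1‑en‑2‑yl)‑5‑methyl‑5,6,7,8‑tetrahydronaphthalene‑2‑carboxylate | OCCC(=C)[C@@H]1CC[C@@H](C)c2c1cc(C(=O)OCc3ccccc3)c(OCc4ccccc4)c2OCc5ccccc5 | intermediate
10 | (S)‑3‑bromo‑2‑methylpropan‑1‑ol | OC[C@H](C)CBr | starting material
11 | benzyl (5R,8S)‑3,4‑bis(benzyloxy)‑8‑{4‑[(5,7‑di‑tert‑butyl‑3‑phenyl‑2,3‑dihydro‑1,3‑benzoxazol‑2‑yl)oxy]but‑1‑en‑2‑yl}‑5‑methyl‑5,6,7,8‑tetrahydronaphthalene‑2‑carboxylate | CC(C)(C)c1cc(C(C)(C)C)c2OC(OCCC(=C)[C@@H]3CC[C@@H](C)c4c3cc(C(=O)OCc5ccccc5)c(OCc6ccccc6)c4OCc7ccccc7)N(c8ccccc8)c2c1 | intermediate (not isolated)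
12 | benzyl (5R,8S)‑3,4‑bis(benzyloxy)‑8‑[(6R)‑7‑hydroxy‑6‑methylhept‑1‑en‑2‑yl]‑5‑methyl‑5,6,7,8‑tetrahydronaphthalene‑2‑carboxylate | OC[C@H](C)CCCC(=C)[C@@H]1CC[C@@H](C)c2c1cc(C(=O)OCc3ccccc3)c(OCc4ccccc4)c2OCc5ccccc5 | intermediate
13 | benzyl (5R,8R)‑3,4‑bis(benzyloxy)‑8‑[(6R)‑1‑hydroperoxy‑7‑hydroxy‑6‑methylhept‑2‑en‑2‑yl]‑5‑methyl‑5,6,7,8‑tetrahydronaphthalene‑2‑carboxylate (E/Z mixture; 8R only through a change in CIP priorities, same geometry as 12) | OC[C@H](C)CCC=C(COO)[C@@H]1CC[C@@H](C)c2c1cc(C(=O)OCc3ccccc3)c(OCc4ccccc4)c2OCc5ccccc5 | intermediate (not isolated)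
14 | benzyl (5R,8R)‑3,4‑bis(benzyloxy)‑8‑[(6R)‑1,7‑dihydroxy‑6‑methylhept‑2‑en‑2‑yl]‑5‑methyl‑5,6,7,8‑tetrahydronaphthalene‑2‑carboxylate (E/Z mixture) | OC[C@H](C)CCC=C(CO)[C@@H]1CC[C@@H](C)c2c1cc(C(=O)OCc3ccccc3)c(OCc4ccccc4)c2OCc5ccccc5 | intermediate (not isolated)
15 | benzyl (5R,8R)‑8‑[(6R)‑1,7‑diacetoxy‑6‑methylhept‑2‑en‑2‑yl]‑3,4‑bis(benzyloxy)‑5‑methyl‑5,6,7,8‑tetrahydronaphthalene‑2‑carboxylate (E/Z mixture) | CC(=O)OC[C@H](C)CCC=C(COC(C)=O)[C@@H]1CC[C@@H](C)c2c1cc(C(=O)OCc3ccccc3)c(OCc4ccccc4)c2OCc5ccccc5 | intermediate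
16 | benzyl (5R,8S)‑8‑[(2S,6R)‑1,7‑diacetoxy‑6‑methylheptan‑2‑yl]‑3,4‑bis(benzyloxy)‑5‑methyl‑5,6,7,8‑tetrahydronaphthalene‑2‑carboxylate | CC(=O)OC[C@H](C)CCC[C@H](COC(C)=O)[C@@H]1CC[C@@H](C)c2c1cc(C(=O)OCc3ccccc3)c(OCc4ccccc4)c2OCc5ccccc5 | intermediate
17 | (5R,8S)‑8‑[(2S,6R)‑1,7‑diacetoxy‑6‑methylheptan‑2‑yl]‑3,4‑dihydroxy‑5‑methyl‑5,6,7,8‑tetrahydronaphthalene‑2‑carboxylic acid (CNP0245723.1) | CC(=O)OC[C@H](C)CCC[C@H](COC(C)=O)[C@@H]1CC[C@@H](C)c2c1cc(C(=O)O)c(O)c2O | target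

**Step count and risks**
Total step count: 9. Longest linear sequence: 8 steps (from 3 through steps 2 to 9); 7 steps from carvone 1.

Stereocentres: C4 is bought in 1, C15 is bought in 10, C1 is set in step 1 and C11 in step 8, both under control of C4.

The three steps most likely to fail:

Step 4 (the proposed new benzannulation). Possible failures are proton transfer from 5 to the enolate, closure of 6 through oxygen onto the ester to give a 2‑pyranone, and a slow aldol onto the hindered ketone. The fallback uses known chemistry, sets out from 2 and comes back at 8. Ketone 2 is formylated at the CH2 (LiN(i‑Pr)2, THF, −78 °C; CF3CH2OCHO) to (2R,5S)‑6‑(hydroxymethylidene)‑2‑methyl‑5‑(prop‑1‑en‑2‑yl)cyclohexan‑1‑one F1. F1 is then condensed with β‑keto ester 4 in the classical phenol synthesis from hydroxymethylene ketones and acetoacetic esters (piperidinium acetate, PhMe, 60 °C; then K2CO3, DMF, 70 °C; then BnBr). Knoevenagel condensation gives the same dienone 6, which closes to phenol 7 and is benzylated to 8. Step 3 and compound 5 are then not needed.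

Step 7 (singlet‑oxygen ene reaction). 1,1‑Disubstituted alkenes react slowly with singlet oxygen, and the electron‑rich arene may be oxidised on long irradiation. The fallback sets out from 12 and comes back at 15. Ene‑type allylic chlorination (NaOCl, CeCl3·7H2O, CH2Cl2/H2O, 0 °C) gives the transposed allylic chloride benzyl (5R,8R)‑3,4‑bis(benzyloxy)‑8‑[(6R)‑1‑chloro‑7‑hydroxy‑6‑methylhept‑2‑en‑2‑yl]‑5‑methyl‑5,6,7,8‑tetrahydronaphthalene‑2‑carboxylate F2. Displacement with CsOAc (DMF, 50 °C) gives the mono‑acetate benzyl (5R,8R)‑8‑[(6R)‑1‑acetoxy‑7‑hydroxy‑6‑methylhept‑2‑en‑2‑yl]‑3,4‑bis(benzyloxy)‑5‑methyl‑5,6,7,8‑tetrahydronaphthalene‑2‑carboxylate F3, and Ac2O/pyridine then gives 15.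

Step 8 (configuration at C11). The facial preference is predicted by analogy, not demonstrated on this ring system, and may be weak or reversed. The fallback sets out from 12 and comes back at 16, skipping step 7. In 12 the chain arm and the carbon that becomes C18 are interchanged relative to 15, so hydroboration under the same facial rule gives the opposite configuration at C11. If hydrogenation of 15 gives mainly the C11 epimer, 12 is therefore hydroborated (9‑BBN, THF, 0 °C → rt; NaBO3·4H2O) to the diol benzyl (5R,8S)‑3,4‑bis(benzyloxy)‑8‑[(2S,6R)‑1,7‑dihydroxy‑6‑methylheptan‑2‑yl]‑5‑methyl‑5,6,7,8‑tetrahydronaphthalene‑2‑carboxylate F4, which Ac2O/pyridine converts to 16. If the hydrogenation is merely unselective, the diastereomers of 16 are separated by chromatography.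

**Further compounds**
F1 | step 4 | (2R,5S)‑6‑(hydroxymethylidene)‑2‑methyl‑5‑(prop‑1‑en‑2‑yl)cyclohexan‑1‑one | CC(=C)[C@@H]1CC[C@@H](C)C(=O)C1=CO
F2 | step 7 | benzyl (5R,8R)‑3,4‑bis(benzyloxy)‑8‑[(6R)‑1‑chloro‑7‑hydroxy‑6‑methylhept‑2‑en‑2‑yl]‑5‑methyl‑5,6,7,8‑tetrahydronaphthalene‑2‑carboxylate | OC[C@H](C)CCC=C(CCl)[C@@H]1CC[C@@H](C)c2c1cc(C(=O)OCc3ccccc3)c(OCc4ccccc4)c2OCc5ccccc5
F3 | step 7 | benzyl (5R,8R)‑8‑[(6R)‑1‑acetoxy‑7‑hydroxy‑6‑methylhept‑2‑en‑2‑yl]‑3,4‑bis(benzyloxy)‑5‑methyl‑5,6,7,8‑tetrahydronaphthalene‑2‑carboxylate | OC[C@H](C)CCC=C(COC(C)=O)[C@@H]1CC[C@@H](C)c2c1cc(C(=O)OCc3ccccc3)c(OCc4ccccc4)c2OCc5ccccc5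
F4 | step 8 | benzyl (5R,8S)‑3,4‑bis(benzyloxy)‑8‑[(2S,6R)‑1,7‑dihydroxy‑6‑methylheptan‑2‑yl]‑5‑methyl‑5,6,7,8‑tetrahydronaphthalene‑2‑carboxylate | OC[C@H](C)CCC[C@H](CO)[C@@H]1CC[C@@H](C)c2c1cc(C(=O)OCc3ccccc3)c(OCc4ccccc4)c2OCc5ccccc5
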